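**Strategy**

Everything rests on disconnecting the bond between C6 of the (R)-2-methylbutanoyl chroman and the bridging methine carbon. Both aromatic rings belong to 5,7-dihydroxychromans whose C6 lies between the two phenolic oxygens O5 and O7: in the isobutyryl half this lets a C6-benzylic sulfone collapse to an ortho-quinone methide, in the other half it makes C6 the only free, strongly nucleophilic ring carbon. A cinchona squaramide catalysed Friedel-Crafts addition joins the two fully elaborated, unprotected halves at this hindered diarylmethine and sets its (R) configuration in the same operation. The precursor is a racemic tosyl sulfone assembled from the isobutyryl chroman, 6-methylheptanal and sulfinate.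

Key step: step 5

Remark: 6-methylheptanal and (R)-2-methylbutanoic acid are taken as catalogue compounds. The squaramide pseudoenantiomer in step 5 is chosen to deliver 13, and its sense of induction would be confirmed on the first run.

**Route**

Step 1
Reactants: 1 phloroglucinol (benzene-1,3,5-triol); 2 isoprene
Product: 3 2,2-dimethylchromane-5,7-diol
Conditions: 1 (3 equiv), 2 (1 equiv), Amberlyst 15, THF/heptane, 65 °C
Reagents that add atoms: none
Why: Acid-catalysed Friedel-Crafts prenylation followed by Markovnikov hydroalkoxylation of the prenyl alkene by the neighbouring hydroxyl (chroman annulation of a phenol with isoprene) should give a single mono-chroman because 1 is threefold symmetric, and its excess holds back a second annulation.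

Step 2
Reactants: 3 2,2-dimethylchromane-5,7-diol; 4 isobutyryl chloride
Product: 5 1-(5,7-dihydroxy-2,2-dimethylchroman-8-yl)-2-methylpropan-1-one
Conditions: 4 (1.1 equiv), AlCl3 (3 equiv), PhNO2/CH2Cl2, 0 °C to rt; aq. HCl work-up, chromatography to remove the minor 6-acyl isomer
Reagents that add atoms: none
Why: Friedel-Crafts acylation of the aluminium phenoxide should favour C8, flanked by the tied-back ring oxygen and one hydroxyl, over C6, which sits between two aluminium-bound phenoxides (the same preference is known for 5,7-dihydroxycoumarins), and the first acyl group deactivates the ring against a second acylation.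

Step 3
Reactants: 5 1-(5,7-dihydroxy-2,2-dimethylchroman-8-yl)-2-methylpropan-1-one; 6 6-methylheptanal
Product: 8 1-[5,7-dihydroxy-2,2-dimethyl-6-[6-methyl-1-(4-methylbenzenesulfonyl)heptyl]chroman-8-yl]-2-methylpropan-1-one (racemic), via carbinol 7 (not isolated)
Conditions: 6 (1.5 equiv), TolSO2Na (2 equiv), HCO2H/H2O 1:1, rt
Reagents that add atoms: sodium p-toluenesulfinate, Cc1ccc(cc1)S(=O)[O-].[Na+]
Why: Three-component sulfonylalkylation of an electron-rich phenol (Mannich-type, as used for 2-(1-tosylalkyl)phenols): hydroxyalkylation at C6, the only unsubstituted ring carbon of 5, gives carbinol 7, which ionises in the acidic medium to the oxygen-stabilised benzylic cation and is captured at sulfur by excess sulfinic acid, which should outcompete a second molecule of 5; the sulfone-bearing centre is racemic and is erased in step 5.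

Step 4
Reactants: 3 2,2-dimethylchromane-5,7-diol; 9 (R)-2-methylbutanoic acid
Product: 11 (2R)-1-(5,7-dihydroxy-2,2-dimethylchroman-8-yl)-2-methylbutan-1-one, via (R)-2-methylbutanoyl chloride 10 (not isolated)
Conditions: 9, (COCl)2 (1.05 equiv), cat. DMF, CH2Cl2, 0 °C to rt; solution added to 3, AlCl3 (3 equiv), PhNO2/CH2Cl2, −10 to 0 °C; aq. HCl work-up, chromatography
Reagents that add atoms: none
Why: Acid chloride formation under DMF catalysis and low-temperature Friedel-Crafts acylation, directed to C8 as in step 2, should carry the purchased α-stereocentre through unchanged because no base is present to form a ketene and the product ketone is held as an aluminium chelate.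

Step 5
Reactants: 8 racemic tosyl sulfone; 11 (2R)-1-(5,7-dihydroxy-2,2-dimethylchroman-8-yl)-2-methylbutan-1-one
Product: 13 1-[6-[(1R)-1-[5,7-dihydroxy-2,2-dimethyl-8-[(2R)-2-methylbutanoyl]chroman-6-yl]-6-methylheptyl]-5,7-dihydroxy-2,2-dimethylchroman-8-yl]-2-methylpropan-1-one, via o-quinone methide 12 (not isolated)
Conditions: 8 (1.0 equiv), 11 (1.2 equiv), quinine- or quinidine-derived 3,5-bis(trifluoromethyl)phenyl squaramide (10 mol%, the pseudoenantiomer that gives 13), solid Na2CO3 (1.5 equiv), CHCl3, −20 to 0 °C
Reagents that add atoms: none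
Why: Carbonate-mediated 1,4-elimination of p-toluenesulfinate from the phenoxide of 8 releases o-quinone methide 12 at low concentration, and C6 of 11 adds to its exocyclic carbon, after which tautomerisation restores both aromatic rings. The closest known reaction type is the tertiary amine-squaramide catalysed enantioselective Friedel-Crafts (conjugate) arylation of o-quinone methides generated in situ from 2-(1-tosylalkyl)phenols with naphthols and other acidic phenols. No ring is closed. The new diarylmethine stereocentre is catalyst-controlled: the squaramide N-H bonds should bind the C5 carbonyl of 12 (O7-H stays chelated to the isobutyryl carbonyl), the protonated quinuclidine pairs with the O5 phenoxide of 11, and this assembly exposes one face of the E-configured exocyclic C=C, while the remote (R)-centre of 11 has no influence. The step needs hetero- over homo-coupling and C- over O-alkylation: only 8 can form a quinone methide, only C6 of 11 is unsubstituted, and O-adducts revert. Low temperature and mild base should suppress retro-Friedel-Crafts scrambling and enolisation of the α-stereocentre.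

**Compound list**

1 | phloroglucinol (benzene-1,3,5-triol) | Oc1cc(O)cc(O)c1 | starting material
2 | isoprene | C=CC(C)=C | starting material
3 | 2,2-dimethylchromane-5,7-diol | CC1(C)CCc2c(O)cc(O)cc2O1 | intermediate
4 | isobutyryl chloride | CC(C)C(Cl)=O | starting material
5 | 1-(5,7-dihydroxy-2,2-dimethylchroman-8-yl)-2-methylpropan-1-one | CC(C)C(=O)c1c(O)cc(O)c2CCC(C)(C)Oc12 | intermediate
6 | 6-methylheptanal | CC(C)CCCCC=O | starting material
7 | 1-[5,7-dihydroxy-6-(1-hydroxy-6-methylheptyl)-2,2-dimethylchroman-8-yl]-2-methylpropan-1-one (carbinol, racemic) | CC(C)CCCCC(O)c1c(O)c2CCC(C)(C)Oc2c(C(=O)C(C)C)c1O | intermediate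
8 | 1-[5,7-dihydroxy-2,2-dimethyl-6-[6-methyl-1-(4-methylbenzenesulfonyl)heptyl]chroman-8-yl]-2-methylpropan-1-one (racemic) | CC(C)CCCCC(c1c(O)c2CCC(C)(C)Oc2c(C(=O)C(C)C)c1O)S(=O)(=O)c1ccc(C)cc1 | intermediate
9 | (R)-2-methylbutanoic acid | CC[C@@H](C)C(O)=O | starting material
10 | (R)-2-methylbutanoyl chloride | CC[C@@H](C)C(Cl)=O | intermediate
11 | (2R)-1-(5,7-dihydroxy-2,2-dimethylchroman-8-yl)-2-methylbutan-1-one | CC[C@@H](C)C(=O)c1c(O)cc(O)c2CCC(C)(C)Oc12 | intermediate
12 | (6E)-7-hydroxy-2,2-dimethyl-6-(6-methylheptylidene)-8-(2-methylpropanoyl)-3,4-dihydro-2H-chromen-5(6H)-one (o-quinone methide) | CC(C)CCCC/C=C1/C(=O)C2=C(OC(C)(C)CC2)C(C(=O)C(C)C)=C1O | intermediate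
13 | 1-[6-[(1R)-1-[5,7-dihydroxy-2,2-dimethyl-8-[(2R)-2-methylbutanoyl]chroman-6-yl]-6-methylheptyl]-5,7-dihydroxy-2,2-dimethylchroman-8-yl]-2-methylpropan-1-one | CC[C@@H](C)C(=O)c1c(O)c([C@H](CCCCC(C)C)c2c(O)c3c(c(C(=O)C(C)C)c2O)OC(C)(C)CC3)c(O)c2c1OC(C)(C)CC2 | target

**Step count and risks**

Total step count: 5. Longest linear sequence: 4 (steps 1, 2, 3, 5).

Steps most likely to fail:

1. Step 5. The process at risk is facial discrimination in the addition to 12: oxygen sits on both sides of C6, so either alkylidene geometry or carbonyl tautomer can reach the catalyst, and uncatalysed addition of the sodium phenoxide competes, so that a mixture of methine epimers results. Fallback: setting out from 8 and 11, the union is run without chiral control (K2CO3, CH2Cl2/H2O, 0 °C) to give 13 together with its methine epimer, 1-[6-[(1S)-1-[5,7-dihydroxy-2,2-dimethyl-8-[(2R)-2-methylbutanoyl]chroman-6-yl]-6-methylheptyl]-5,7-dihydroxy-2,2-dimethylchroman-8-yl]-2-methylpropan-1-one F1, expected in comparable amounts. The two diastereomers are separated by preparative HPLC on an amylose carbamate chiral stationary phase, and the route is rejoined at 13.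

2. Step 4. The processes at risk are acylation at C6 in competition with C8 and erosion of the α-stereocentre through enolisation of the acylium ion or a ketene pathway under AlCl3. Fallback: setting out from 3, both hydroxyls are benzylated (BnBr, K2CO3, DMF) to give 5,7-bis(benzyloxy)-2,2-dimethylchromane F2. Bromination with NBS (CH2Cl2, −78 °C) should go to the less hindered C8 and give 8-bromo-5,7-bis(benzyloxy)-2,2-dimethylchromane F3. Acid 9 is converted (CDI, MeNHOMe·HCl, CH2Cl2) into (R)-N-methoxy-N,2-dimethylbutanamide F4. Bromine-lithium exchange on F3 (n-BuLi, THF, −78 °C) and addition of F4 should give (2R)-1-[5,7-bis(benzyloxy)-2,2-dimethylchroman-8-yl]-2-methylbutan-1-one F5. Hydrogenolysis (H2, Pd/C, EtOAc, rt) removes both benzyl groups, and the route is rejoined at 11.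

3. Step 3. The process at risk is capture of the benzylic cation derived from carbinol 7 by a second molecule of 5 (symmetrical dimer formation) faster than by sulfinate. Fallback: setting out from 5 and 6, the three-component condensation is run with 4-methylbenzenethiol (cat. TsOH, CH2Cl2, rt), a far better trap for the cation, to give the sulfide 1-[5,7-dihydroxy-2,2-dimethyl-6-[6-methyl-1-(4-methylphenylsulfanyl)heptyl]chroman-8-yl]-2-methylpropan-1-one F6. Oxidation at sulfur (mCPBA, 2.2 equiv, CH2Cl2, 0 °C) then rejoins the route at 8.

**Further compounds**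

F1 | step 5 | 1-[6-[(1S)-1-[5,7-dihydroxy-2,2-dimethyl-8-[(2R)-2-methylbutanoyl]chroman-6-yl]-6-methylheptyl]-5,7-dihydroxy-2,2-dimethylchroman-8-yl]-2-methylpropan-1-one | CC[C@@H](C)C(=O)c1c(O)c([C@@H](CCCCC(C)C)c2c(O)c3c(c(C(=O)C(C)C)c2O)OC(C)(C)CC3)c(O)c2c1OC(C)(C)CC2
F2 | step 4 | 5,7-bis(benzyloxy)-2,2-dimethylchromane | CC1(C)CCc2c(OCc3ccccc3)cc(OCc3ccccc3)cc2O1
F3 | step 4 | 8-bromo-5,7-bis(benzyloxy)-2,2-dimethylchromane | CC1(C)CCc2c(OCc3ccccc3)cc(OCc3ccccc3)c(Br)c2O1
F4 | step 4 | (R)-N-methoxy-N,2-dimethylbutanamide | CC[C@@H](C)C(=O)N(C)OC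
F5 | step 4 | (2R)-1-[5,7-bis(benzyloxy)-2,2-dimethylchroman-8-yl]-2-methylbutan-1-one | CC[C@@H](C)C(=O)c1c(OCc2ccccc2)cc(OCc2ccccc2)c2CCC(C)(C)Oc12
F6 | step 3 | 1-[5,7-dihydroxy-2,2-dimethyl-6-[6-methyl-1-(4-methylphenylsulfanyl)heptyl]chroman-8-yl]-2-methylpropan-1-one | CC(C)CCCCC(Sc1ccc(C)cc1)c1c(O)c2CCC(C)(C)Oc2c(C(=O)C(C)C)c1O
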